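**Retrosynthetic overview**
- Feature: C2, C3 and C4 of ring C form a propane chain that bears ring B on its middle carbon and an oxygen on each end carbon. The only stereocentre, C3, is therefore the centre of a hidden 2-aryl-1,3-propanediol with two enantiotopic CH2OH arms. C4a of ring A, which must bond to C4, lies next to the O1-bearing C8a and opposite the 7-OMe carbon, so it is the most nucleophilic free site of ring A.
- Last disconnections: the 2'-O–Si bond (fluoride) and the C6–prenyl bond (Stille coupling on a C6 bromide, which holds the place of the acid-sensitive prenyl group).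
- Key disconnection: C4–C4a, made by intramolecular Friedel–Crafts acylation of the (S)-3-aryloxy-2-arylpropanoic acid. Ring C is the only ring built; rings A and B are bought as the two bromophenols.
- The acid comes from a lipase-made (S)-monoacetate. The free arm becomes the C2–O1 ether (Mitsunobu) and the acetate arm becomes the C4 carboxyl group.
- The prochiral diol comes from palladium-catalysed arylation of diethyl malonate with silylated 2-bromo-5-methoxyphenol, followed by hydride reduction.

Key step: step 8

Assumption: the lipase is taken to acylate the pro-S CH2OH arm of the prochiral diol, as the 3S series requires; this sense must be confirmed on the first batch, and the fallback to step 4 covers the opposite outcome.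
Assumption: tributyl(3-methylbut-2-enyl)stannane is bought as such.

Step 1
Reactants: 1 2-bromo-5-methoxyphenol
Product: 2 (2-bromo-5-methoxyphenoxy)triisopropylsilane
Conditions: TIPSCl (1.2 equiv), imidazole (2.5 equiv), DMF, rt
Reagents that add atoms: chlorotriisopropylsilane (TIPSCl), CC(C)[Si](Cl)(C(C)C)C(C)C
Why: Imidazole-promoted O-silylation of a phenol, and the bulky triisopropylsilyl ether is chosen because it should outlast phosphate base, hydride, Mitsunobu, oxoammonium and trifluoroacetic acid conditions and still leave with fluoride in a non-basic medium at the end.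

Step 2
Reactants: 2 (2-bromo-5-methoxyphenoxy)triisopropylsilane; 3 diethyl malonate
Product: 4 diethyl 2-[4-methoxy-2-(triisopropylsilyloxy)phenyl]malonate
Conditions: Pd(dba)2 (2 mol %), P(t-Bu)3 (4 mol %), K3PO4 (3 equiv), toluene, 70 °C
Reagents that add atoms: none
Why: Palladium-catalysed α-arylation of a malonate, in which the electron-rich and bulky P(t-Bu)3 speeds both oxidative addition of zerovalent palladium into the electron-rich ortho-substituted C–Br bond and reductive elimination from the crowded arylpalladium enolate, while anhydrous K3PO4 in toluene leaves the aryl silyl ether alone.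

Step 3
Reactants: 4 diethyl 2-[4-methoxy-2-(triisopropylsilyloxy)phenyl]malonate
Product: 5 2-[4-methoxy-2-(triisopropylsilyloxy)phenyl]propane-1,3-diol (prochiral)
Conditions: LiAlH4 (2.5 equiv), THF, 0 °C (malonate added to the hydride)
Reagents that add atoms: none
Why: Hydride reduction of both esters to the prochiral 1,3-diol, run by adding the malonate to cold excess LiAlH4 so that reduction outruns deprotonation of the acidic malonate C–H and the aluminium alkoxides formed are too weakly nucleophilic to pull the silyl group off the phenol oxygen.

Step 4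
Reactants: 5 2-[4-methoxy-2-(triisopropylsilyloxy)phenyl]propane-1,3-diol
Product: 6 (S)-3-hydroxy-2-[4-methoxy-2-(triisopropylsilyloxy)phenyl]propyl acetate
Conditions: Burkholderia cepacia lipase (immobilised), vinyl acetate (5 equiv), t-BuOMe, 30 °C
Reagents that add atoms: vinyl acetate, C=COC(C)=O
Why: Lipase-catalysed irreversible transesterification used as a desymmetrisation, in which the chiral pocket around the acyl-enzyme tells the two enantiotopic CH2OH arms apart and thereby sets the future C3 as S, tautomerisation of the vinyl alcohol released makes the transfer irreversible, and faster second acylation of the minor monoacetate should raise the enantiopurity of what remains.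

Step 5
Reactants: 6 (S)-3-hydroxy-2-[4-methoxy-2-(triisopropylsilyloxy)phenyl]propyl acetate; 7 4-bromo-3-methoxyphenol
Product: 8 (S)-3-(4-bromo-3-methoxyphenoxy)-2-[4-methoxy-2-(triisopropylsilyloxy)phenyl]propyl acetate
Conditions: PPh3 (1.3 equiv), diisopropyl azodicarboxylate (DIAD, 1.3 equiv), toluene, 0 °C → rt
Reagents that add atoms: none
Why: Mitsunobu etherification, in which the free primary alcohol is activated as its alkoxyphosphonium salt and displaced by the phenoxide of 7 at a CH2 carbon, so the stereocentre next to it is not involved and the near-neutral medium gives the acetate no occasion to shift to the other arm.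

Step 6
Reactants: 8 (S)-3-(4-bromo-3-methoxyphenoxy)-2-[4-methoxy-2-(triisopropylsilyloxy)phenyl]propyl acetate
Product: 9 (R)-3-(4-bromo-3-methoxyphenoxy)-2-[4-methoxy-2-(triisopropylsilyloxy)phenyl]propan-1-ol (R by a change of CIP ranking only)
Conditions: i-Bu2AlH (2.5 equiv), CH2Cl2, −78 °C
Reagents that add atoms: none
Why: Reductive cleavage of the acetate by an aluminium hydride at low temperature, preferred to carbonate methanolysis because no free alkoxide or methoxide is formed that could attack or take over the phenolic silyl group, and the aryl bromide and aryl ethers are inert to it.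

Step 7
Reactants: 9 (R)-3-(4-bromo-3-methoxyphenoxy)-2-[4-methoxy-2-(triisopropylsilyloxy)phenyl]propan-1-ol
Product: 11 (S)-3-(4-bromo-3-methoxyphenoxy)-2-[4-methoxy-2-(triisopropylsilyloxy)phenyl]propanoic acid, via aldehyde 10 (not isolated)
Conditions: TEMPO (0.2 equiv), PhI(OAc)2 (2.5 equiv), CH2Cl2/H2O (2:1), 0 °C → rt
Reagents that add atoms: water, O
Why: TEMPO-catalysed oxidation with PhI(OAc)2 as terminal oxidant, in which the oxoammonium salt takes the primary alcohol to aldehyde 10 and the hydrate of 10 is oxidised on at once in the weakly acidic two-phase medium, so the enolisable and elimination-prone α-aryl-β-aryloxy aldehyde never meets base and no chlorine-based oxidant threatens the electron-rich rings.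

Step 8
Reactants: 11 (S)-3-(4-bromo-3-methoxyphenoxy)-2-[4-methoxy-2-(triisopropylsilyloxy)phenyl]propanoic acid
Product: 13 (S)-6-bromo-7-methoxy-3-[4-methoxy-2-(triisopropylsilyloxy)phenyl]chroman-4-one, via mixed anhydride 12 (not isolated)
Conditions: (CF3CO)2O (3 equiv), CH2Cl2, −20 → 0 °C; cold pH 7 phosphate buffer
Reagents that add atoms: trifluoroacetic anhydride, O=C(OC(=O)C(F)(F)F)C(F)(F)F (its acyl group stands only in intermediate 12; none of its atoms stays in 13)
Why: Intramolecular Friedel–Crafts acylation: (CF3CO)2O turns acid 11 into the acyl trifluoroacetate 12, the CF3CO2H released in that event activates 12 toward an acylium-like species, ring A carbon C4a attacks the acyl carbon, and loss of the proton from the arenium ion gives the aryl ketone. The closest known reaction type is the anhydride- or acid-mediated cyclisation of 3-aryloxypropanoic acids to chroman-4-ones. Ring C, the only ring made, closes in a 6-exo mode, since the C–O π bond that is broken lies outside the new ring O1–C2–C3–C4–C4a–C8a. No stereocentre is created; C3 is carried over from the lipase step and should hold because no base is present to open a ketene or enolate path and the temperature stays at or below 0 °C, where acid-catalysed enolisation is slow. Site selectivity is needed between the two carbons ortho to O1: C4a is para to the methoxy group and unhindered, whereas the other carbon lies between two oxygens and is screened by the methoxy methyl group, which the neighbouring bromine pushes toward it. With the 2'-oxygen capped by the bulky silyl group the competing five-membered lactone (a benzofuran-2-one) should not form, and the bromine reserves C6 for a prenyl group that would not outlast the acid.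

Step 9
Reactants: 13 (S)-6-bromo-7-methoxy-3-[4-methoxy-2-(triisopropylsilyloxy)phenyl]chroman-4-one; 14 tributyl(3-methylbut-2-enyl)stannane
Product: 15 (S)-7-methoxy-6-(3-methylbut-2-enyl)-3-[4-methoxy-2-(triisopropylsilyloxy)phenyl]chroman-4-one
Conditions: Pd(PPh3)4 (5 mol %), toluene (degassed), 100 °C
Reagents that add atoms: none
Why: Stille cross-coupling, in which zerovalent palladium inserts into the C6–Br bond, the allylic stannane transfers the prenyl group and reductive elimination at the less substituted allyl terminus gives the linear isomer, all without base so that the α-aryl ketone stereocentre C3 is not enolised.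

Step 10
Reactants: 15 (S)-7-methoxy-6-(3-methylbut-2-enyl)-3-[4-methoxy-2-(triisopropylsilyloxy)phenyl]chroman-4-one
Product: 16 (S)-3-(2-hydroxy-4-methoxyphenyl)-7-methoxy-6-(3-methylbut-2-enyl)chroman-4-one (target CNP0208718.1)
Conditions: HF·pyridine, pyridine, THF, 0 °C → rt
Reagents that add atoms: none
Why: Fluoride-driven cleavage of the aryl silyl ether by the strength of the Si–F bond, carried out in a pyridine-buffered weakly acidic medium so that the phenol is set free without passing through a basic phenoxide that would epimerise C3 and without enough acidity to protonate the prenyl alkene or to dehydrate the 2'-hydroxy ketone toward a benzofuran.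

**Compound list**
1 | 2-bromo-5-methoxyphenol | COc1ccc(Br)c(O)c1 | starting material
2 | (2-bromo-5-methoxyphenoxy)triisopropylsilane | COc1ccc(Br)c(O[Si](C(C)C)(C(C)C)C(C)C)c1 | intermediate
3 | diethyl malonate | CCOC(=O)CC(=O)OCC | starting material
4 | diethyl 2-[4-methoxy-2-(triisopropylsilyloxy)phenyl]malonate | CCOC(=O)C(C(=O)OCC)c1ccc(OC)cc1O[Si](C(C)C)(C(C)C)C(C)C | intermediate
5 | 2-[4-methoxy-2-(triisopropylsilyloxy)phenyl]propane-1,3-diol | COc1ccc(C(CO)CO)c(O[Si](C(C)C)(C(C)C)C(C)C)c1 | intermediate
6 | (S)-3-hydroxy-2-[4-methoxy-2-(triisopropylsilyloxy)phenyl]propyl acetate | COc1ccc([C@@H](CO)COC(C)=O)c(O[Si](C(C)C)(C(C)C)C(C)C)c1 | intermediate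
7 | 4-bromo-3-methoxyphenol | COc1cc(O)ccc1Br | starting material
8 | (S)-3-(4-bromo-3-methoxyphenoxy)-2-[4-methoxy-2-(triisopropylsilyloxy)phenyl]propyl acetate | COc1ccc([C@@H](COc2ccc(Br)c(OC)c2)COC(C)=O)c(O[Si](C(C)C)(C(C)C)C(C)C)c1 | intermediate
9 | (R)-3-(4-bromo-3-methoxyphenoxy)-2-[4-methoxy-2-(triisopropylsilyloxy)phenyl]propan-1-ol | COc1ccc([C@@H](COc2ccc(Br)c(OC)c2)CO)c(O[Si](C(C)C)(C(C)C)C(C)C)c1 | intermediate
10 | (S)-3-(4-bromo-3-methoxyphenoxy)-2-[4-methoxy-2-(triisopropylsilyloxy)phenyl]propanal (not isolated) | COc1ccc([C@@H](COc2ccc(Br)c(OC)c2)C=O)c(O[Si](C(C)C)(C(C)C)C(C)C)c1 | intermediate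
11 | (S)-3-(4-bromo-3-methoxyphenoxy)-2-[4-methoxy-2-(triisopropylsilyloxy)phenyl]propanoic acid | COc1ccc([C@@H](COc2ccc(Br)c(OC)c2)C(=O)O)c(O[Si](C(C)C)(C(C)C)C(C)C)c1 | intermediate
12 | (S)-3-(4-bromo-3-methoxyphenoxy)-2-[4-methoxy-2-(triisopropylsilyloxy)phenyl]propanoic trifluoroacetic anhydride (not isolated) | COc1ccc([C@@H](COc2ccc(Br)c(OC)c2)C(=O)OC(=O)C(F)(F)F)c(O[Si](C(C)C)(C(C)C)C(C)C)c1 | intermediate
13 | (S)-6-bromo-7-methoxy-3-[4-methoxy-2-(triisopropylsilyloxy)phenyl]chroman-4-one | COc1ccc([C@H]2COc3cc(OC)c(Br)cc3C2=O)c(O[Si](C(C)C)(C(C)C)C(C)C)c1 | intermediate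
14 | tributyl(3-methylbut-2-enyl)stannane | CCCC[Sn](CCCC)(CCCC)CC=C(C)C | starting material
15 | (S)-7-methoxy-6-(3-methylbut-2-enyl)-3-[4-methoxy-2-(triisopropylsilyloxy)phenyl]chroman-4-one | COc1ccc([C@H]2COc3cc(OC)c(CC=C(C)C)cc3C2=O)c(O[Si](C(C)C)(C(C)C)C(C)C)c1 | intermediate
16 | (S)-3-(2-hydroxy-4-methoxyphenyl)-7-methoxy-6-(3-methylbut-2-enyl)chroman-4-one | COc1ccc([C@H]2COc3cc(OC)c(CC=C(C)C)cc3C2=O)c(O)c1 | target

Total step count: 10. Longest linear sequence: 10 steps (1 → 16). Enantiopurity should be followed by chiral HPLC at 6, 11, 13, 15 and 16.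

**Steps most likely to fail**

Step 8.
- What may go wrong: partial loss of configuration at C3 through acid-catalysed enolisation of the activated acyl compound or of the new ketone. This gets worse if closure onto the bromine-bearing ring needs warming or a stronger acid.
- Fallback: retention is no longer asked of the ring closure, and C3 is set again afterwards. The fallback sets out from 13 of eroded or lost enantiopurity.
- Asymmetric transfer hydrogenation under dynamic kinetic resolution is applied (RuCl(p-cymene)[(S,S)-TsDPEN], HCO2H/Et3N, EtOAc, rt), a reaction known for isoflavanones. Et3N equilibrates C3 while the catalyst reduces the 3S ketone much faster than its mirror image.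
- This should give cis-(3S,4S)-6-bromo-7-methoxy-3-[4-methoxy-2-(triisopropylsilyloxy)phenyl]chroman-4-ol F1, the sense following the usual one for aryl ketones.
- Dess–Martin periodinane (CH2Cl2, 0 °C) then oxidises C4 under neutral conditions, and the route is rejoined at 13.

Step 4.
- What may go wrong: the large ortho-silyloxy group may slow acyl transfer in the enzyme pocket, blur the discrimination between the arms, or steer the enzyme to the pro-R arm.
- Fallback: a small-molecule desymmetrisation whose catalyst exists in both mirror-image forms. It sets out from diol 5.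
- The dinuclear zinc catalyst is made from Et2Zn (10 mol %) and the ProPhenol ligand 2,6-bis{[2-(hydroxydiphenylmethyl)pyrrolidin-1-yl]methyl}-4-methylphenol (5 mol %, the enantiomer that acylates the pro-S arm). It is used with vinyl benzoate in toluene at −15 °C, a reaction known for 2-aryl-1,3-propanediols.
- This should give (S)-3-hydroxy-2-[4-methoxy-2-(triisopropylsilyloxy)phenyl]propyl benzoate F2.
- Mitsunobu etherification with 7 as in step 5 gives (S)-3-(4-bromo-3-methoxyphenoxy)-2-[4-methoxy-2-(triisopropylsilyloxy)phenyl]propyl benzoate F3.
- i-Bu2AlH (CH2Cl2, −78 °C) removes the benzoate, and the route is rejoined at alcohol 9.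

Step 9.
- What may go wrong: allyl transposition on palladium with coupling at the tertiary terminus (reverse prenylation), slow oxidative addition into the electron-rich C6–Br bond, and epimerisation at C3 during long heating.
- Fallback: the five-carbon chain is built in two neutral operations. It sets out from 13.
- Stille coupling with allyltributylstannane (Pd(PPh3)4, toluene, 90 °C), whose less hindered allyl group has two equivalent termini, should give (S)-6-allyl-7-methoxy-3-[4-methoxy-2-(triisopropylsilyloxy)phenyl]chroman-4-one F4.
- Cross-metathesis with excess 2-methylbut-2-ene (second-generation Grubbs catalyst, CH2Cl2, 40 °C), a known way from allylarenes to prenylarenes, rejoins the route at 15.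

**Further compounds**
F1 | step 8 | cis-(3S,4S)-6-bromo-7-methoxy-3-[4-methoxy-2-(triisopropylsilyloxy)phenyl]chroman-4-ol | COc1ccc([C@H]2COc3cc(OC)c(Br)cc3[C@H]2O)c(O[Si](C(C)C)(C(C)C)C(C)C)c1
F2 | step 4 | (S)-3-hydroxy-2-[4-methoxy-2-(triisopropylsilyloxy)phenyl]propyl benzoate | COc1ccc([C@@H](CO)COC(=O)c2ccccc2)c(O[Si](C(C)C)(C(C)C)C(C)C)c1
F3 | step 4 | (S)-3-(4-bromo-3-methoxyphenoxy)-2-[4-methoxy-2-(triisopropylsilyloxy)phenyl]propyl benzoate | COc1ccc([C@@H](COc2ccc(Br)c(OC)c2)COC(=O)c2ccccc2)c(O[Si](C(C)C)(C(C)C)C(C)C)c1
F4 | step 9 | (S)-6-allyl-7-methoxy-3-[4-methoxy-2-(triisopropylsilyloxy)phenyl]chroman-4-one | COc1ccc([C@H]2COc3cc(OC)c(CC=C)cc3C2=O)c(O[Si](C(C)C)(C(C)C)C(C)C)c1
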